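The readings are calculated from invented constants.

- The Q charged is conserved among its forms, but that sets only their sum. As a rough assumption for short times, I took [Q] as close to its charge and the working catalyst as steady. X then grows along a line in time, and the question is how Z starts.

- north-west: Q 0.32 M; E 64 mM; G 380 mM; run made earlier
- flask: Q 0.32 M; E 64 mM; G 250 mM; time 50 min

north-west run (percent of the Q charged)

| time / min | X / % | Z / % |
|---|---|---|
| 0.833 | 2.9 | 0.5 |
| 2.50 | 8.1 | 0 |
| 5.00 | 13.1 | 1.1 |
| 8.00 | 15.8 | 4.2 |
| 10.0 | 14.3 | 4.6 |

(each reading ± 1 percentage point)

1. ratio of X to Z at 12 s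
2. ratio of X to Z at 50 min

- One extreme has Z made directly, on a line too. Its ratio of X to Z then stays constant, and the north-west slopes give 7.04.
- The other extreme has Z rising as a parabola (an induction period). X/Z times the time then stays constant, and I named that product the lag time: the north-west slope of X over the curvature of Z gave 70.4 min.
- The north-west reading of Z at 5.00 min was 1.1%, against 2.30% for the line and 1.15% for the parabola, with a scatter of 1 percentage point. So I leaned towards the parabola, and I carried the lag time to the lower G as a guess, which gave 352 at 12 s.
- The forecast said 100 and 0.5; it held that the readings “cannot exclude a small direct route of a few percent”.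
- The flask gave 394 and 0.0978, so its lag time was 78.8 min.

    Q ⇌ J (K = 13.4, k = 0.0340 min⁻¹)
    Q + E ⇌ E + X (K = 0.221, k = 1.49 M⁻¹ min⁻¹)
    E + J → E + Z (k = 1.14 M⁻¹ min⁻¹)
    E + G ⇌ L (K = 2.13 M⁻¹, k = 15.4 M⁻¹ min⁻¹)

- In these equations, the early slope of X and the early curvature of Z are both proportional to free [E] and [Q], so these cancel. The lag time is then 2 times the constant of the step to X over the product of the forward constants of the steps to J and to Z, or 76.9 min. For the neighbouring flask, with E cut to 0.026 M, the same reckoning keeps 352; that flask gave 403, a lag time of 80.6 min.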